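**Plan**

1. Ring numbering of the target: C1 ketone, C2 bears CH2CO2Me, C3 vinylic CH, C4 carbinol, C5 bears the chain, C6 CH2. The retrosynthesis cuts C3–C4 and C1–C2 together, releasing C2=C3 with the acetate arm as a silylated but-3-ynoate and leaving C4–C5–C6–C1 closed by a C1–C4 bond as a cis-2-alkoxy-3-alkylcyclobutanone. The C5–CH2 bond is cut next, giving geranylgeranyl bromide.
2. Enabling feature: the ketone carbon C1 and the sp3 carbon C4 are bridged by exactly the two sp2 carbons C2=C3, and C4–C5–C6–C1 is a four-carbon chain. The cyclohexenone is therefore a cyclobutanone whose strained C(=O)–Cα bond has taken up an alkyne; that C1–C4 bond is temporary and absent from the target.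
3. Forward order: cyclobutanone is alkylated with the chain via its SAMP hydrazone. A bis(methylsulfanyl) group and a hydride reduction then move the carbonyl to the neighbouring carbon and leave the cis carbinol. Nickel-catalysed ring expansion with the silylalkyne closes the six-membered ring, and fluoride removes the helpers.
4. Stereochemistry: C5 comes from the SAMP auxiliary; C4 comes from hydride delivery anti to the chain on the four-membered ring (cis). Both are carried through the ring expansion with retention; the E alkenes come from geranylgeraniol.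
5. Helpers that are removed again: the C1–C4 ring bond, the C(SMe)2 group (masked ketone), the trimethylsilyl group on the alkyne (orientation) and the silyloxymethyl acetal (chelation, fluoride-labile).

Key step: step 11

Remark: GG = (2E,6E,10E)-3,7,11,15-tetramethylhexadeca-2,6,10,14-tetraen-1-yl. In the ring numbering above the target is (4R,5R), with OH and GG cis.
Assumption: the SAMP azaenolate of cyclobutanone is alkylated with the facial sense established for other cyclic ketones.

**Step 1**
Reactants: 1 (2E,6E,10E)-geranylgeraniol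
Product: 2 (2E,6E,10E)-geranylgeranyl bromide
Conditions: PBr3 (0.4 equiv), Et2O, −10 °C; used crude
Reagents that add atoms: phosphorus tribromide, BrP(Br)Br
Why: SN2 bromination of the primary allylic alcohol via its phosphite ester at low temperature should give the bromide without allylic transposition or loss of E geometry.

**Step 2**
Reactants: 3 cyclobutanone; 4 (S)-1-amino-2-(methoxymethyl)pyrrolidine (SAMP)
Product: 5 (S)-N-cyclobutylidene-2-(methoxymethyl)pyrrolidin-1-amine
Conditions: neat, 60 °C, 4 Å molecular sieves
Reagents that add atoms: none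
Why: Hydrazone condensation of the strained, unhindered ketone with the auxiliary hydrazine should go to completion on removal of water.

**Step 3**
Reactants: 5 SAMP hydrazone of cyclobutanone; 2 geranylgeranyl bromide
Product: 6 (2S)-N-[(2S)-2-GG-cyclobutylidene]-2-(methoxymethyl)pyrrolidin-1-amine
Conditions: LiN(i-Pr)2, THF, 0 °C; then 2, −95 °C → −20 °C
Reagents that add atoms: none
Why: SAMP-hydrazone alkylation (Enders hydrazone method): the lithium azaenolate, held rigid by methoxy chelation, should be attacked by the primary allylic bromide (SN2, E geometry kept) on the face left open by the auxiliary, which sets the S centre on the ring.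

**Step 4**
Reactants: 6 alkylated SAMP hydrazone
Product: 8 (2S)-N-[(4R)-2,2-bis(methylsulfanyl)-4-GG-cyclobutylidene]-2-(methoxymethyl)pyrrolidin-1-amine, via mono(methylsulfanyl) hydrazone 7 (not isolated)
Conditions: LiN(i-Pr)2 (1.1 equiv), THF, −78 °C; MeSSO2Me (1.1 equiv); then LiN(i-Pr)2 (1.2 equiv); MeSSO2Me (1.2 equiv), −78 → −20 °C
Reagents that add atoms: S-methyl methanethiosulfonate, CS(=O)(=O)SC
Why: α-Sulfenylation of a hydrazone azaenolate: deprotonation should occur at the unsubstituted α'-methylene, and after the first sulfenylation the sulfur-bearing carbon is the more acidic site, so the second SMe enters the same carbon while the stereocentre on the other α-carbon is untouched (no new stereocentre in 8).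

**Step 5**
Reactants: 8 bis(methylsulfanyl) hydrazone
Product: 9 (4R)-2,2-bis(methylsulfanyl)-4-GG-cyclobutan-1-one
Conditions: saturated aqueous oxalic acid, Et2O, 25 °C (two phases)
Reagents that add atoms: water, O
Why: Mild acidic hydrolysis of the hydrazone should release the ketone without epimerising the α-centre, the dithioketal being stable to acid and the auxiliary being recovered from the aqueous phase.

**Step 6**
Reactants: 9 α,α-bis(methylsulfanyl) ketone
Product: 10 (1R,4R)-2,2-bis(methylsulfanyl)-4-GG-cyclobutan-1-ol (OH and GG cis)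
Conditions: LiBH(s-Bu)3, THF, −78 °C; then H2O
Reagents that add atoms: none
Why: Substrate-controlled hydride reduction: the bulky borohydride should attack the cyclobutanone on the face opposite the adjacent GG group (the C(SMe)2 carbon is symmetric and gives no bias), which places the new OH cis to the chain.

**Step 7**
Reactants: 10 cis-cyclobutanol
Product: 11 {[(1R,4R)-2,2-bis(methylsulfanyl)-4-GG-cyclobutyl]oxymethoxy}tri(propan-2-yl)silane
Conditions: (i-Pr)3SiOCH2Cl, i-Pr2NEt, Bu4NI (cat.), CH2Cl2, 0 → 35 °C
Reagents that add atoms: (triisopropylsiloxy)methyl chloride, ClCO[Si](C(C)C)(C(C)C)C(C)C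
Why: O-Alkylation of the hindered secondary alcohol by the reactive α-chloro ether (as for MOM or SEM ethers) should give an acetal whose inner oxygen can chelate a metal and which fluoride cleaves later.

**Step 8**
Reactants: 11 protected dithioketal
Product: 12 (2R,3R)-3-GG-2-{[tri(propan-2-yl)silyl]oxymethoxy}cyclobutan-1-one (cis)
Conditions: MeI (excess), CaCO3, MeCN–H2O 4:1, 45 °C
Reagents that add atoms: water, O
Why: Alkylative dithioketal hydrolysis (S-methylation, loss of sulfide, trapping of the thionium ion by water) should unmask the ketone under buffered neutral conditions and complete the 1,2-carbonyl transposition without touching the acetal, the alkenes or the α-alkoxy centre.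

**Step 9**
Reactants: 13 4-(trimethylsilyl)but-3-yn-1-ol
Product: 14 4-(trimethylsilyl)but-3-ynoic acid
Conditions: TEMPO (cat.), PhI(OAc)2 (2.2 equiv), MeCN–H2O 1:1, 25 °C
Reagents that add atoms: water, O
Why: Oxoammonium-mediated oxidation of the primary alcohol through the aldehyde hydrate should give the acid under near-neutral conditions that avoid propargyl-to-allenyl isomerisation and loss of the C-silyl group.

**Step 10**
Reactants: 14 4-(trimethylsilyl)but-3-ynoic acid
Product: 15 methyl 4-(trimethylsilyl)but-3-ynoate
Conditions: Me3SiCHN2, toluene–MeOH 4:1, 0 °C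
Reagents that add atoms: trimethylsilyldiazomethane, C[Si](C)(C)C=[N+]=[N-]
Why: Base-free methyl esterification with the diazo reagent should leave the acidic propargylic CH2 untouched, so no allenoate forms.

**Step 11**
Reactants: 12 cis-2-alkoxy-3-GG-cyclobutanone; 15 methyl 4-(trimethylsilyl)but-3-ynoate
Product: 16 methyl 2-[(3R,4R)-6-oxo-4-GG-3-{[tri(propan-2-yl)silyl]oxymethoxy}-2-(trimethylsilyl)cyclohex-1-en-1-yl]acetate
Conditions: Ni(cod)2 (10 mol %), PCy3 (20 mol %), 15 (1.5 equiv, slow addition), toluene, 90 °C
Reagents that add atoms: none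
Why: Proposed new method: zerovalent nickel should couple the C=O of 12 and the alkyne of 15 oxidatively to a spiro oxanickelacyclopentene (new bond from the carbonyl carbon to the alkyne carbon that bears CH2CO2Me, silicon-bearing carbon on nickel), β-carbon elimination then opens the strained four-membered ring between the carbonyl carbon and the oxygen-bearing carbon, and C–C reductive elimination from the seven-membered nickelacycle joins that carbon to the silicon-bearing alkyne carbon. The closest known reaction type is the nickel-catalysed intermolecular insertion of alkynes into 3-substituted cyclobutanones and into 3-oxetanones or 3-azetidinones (formal [4+2]); its use on an unsymmetrical 2-alkoxycyclobutanone with cleavage on the oxygenated side is the untested part. The six-membered ring is closed by two-carbon ring expansion of the cyclobutanone, the last bond being made by reductive elimination and not by cyclisation of an open chain, and the release of about 26 kcal/mol of ring strain drives it. No stereocentre is created: C5 is a spectator and C4 passes from carbon to nickel to carbon with retention in both steps, so the cis pair of 12 is carried into 16. The selectivity needed between the two ring bonds at the carbonyl is secured by the acetal oxygen, which lies cis to the nickel alkoxide (the alkyne adds to the ketone face opposite both substituents), chelates nickel so that Ni–O–C–C(O) is held syn-periplanar for β-carbon elimination, and stabilises the resulting α-alkoxyalkyl nickel. The orientation of the alkyne is secured by the trimethylsilyl group, which in oxidative cyclisations of silylalkynes ends next to nickel and therefore on C3, where step 12 removes it.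

**Step 12**
Reactants: 16 ring-expanded silyl enone
Product: 18 methyl 2-[(3R,4R)-3-hydroxy-6-oxo-4-GG-cyclohex-1-en-1-yl]acetate (target), via hydroxy vinylsilane 17 (not isolated)
Conditions: Bu4NF (3 equiv), THF, 0 → 25 °C; then pH 7 buffer
Reagents that add atoms: none
Why: Fluoride should cleave the Si–O bond of the acetal, the hemiacetal alkoxide loses formaldehyde to give the C4 alkoxide of 17, and this alkoxide attacks the neighbouring C3 silicon (hydroxyl-assisted protodesilylation of a β-hydroxy vinylsilane by a Brook-type carbon-to-oxygen silyl shift), after which protonation and O-desilylation give the target with both stereocentres and the alkene position unchanged.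

**Compound list**

1 | (2E,6E,10E)-3,7,11,15-tetramethylhexadeca-2,6,10,14-tetraen-1-ol (geranylgeraniol) | OC/C=C(\C)CC/C=C(\C)CC/C=C(\C)CCC=C(C)C | starting material
2 | (2E,6E,10E)-1-bromo-3,7,11,15-tetramethylhexadeca-2,6,10,14-tetraene (geranylgeranyl bromide) | BrC/C=C(\C)CC/C=C(\C)CC/C=C(\C)CCC=C(C)C | intermediate
3 | cyclobutanone | O=C1CCC1 | starting material
4 | (S)-1-amino-2-(methoxymethyl)pyrrolidine (SAMP) | COC[C@@H]1CCCN1N | starting material
5 | (S)-N-cyclobutylidene-2-(methoxymethyl)pyrrolidin-1-amine | COC[C@@H]1CCCN1N=C1CCC1 | intermediate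
6 | (2S)-N-[(2S)-2-GG-cyclobutylidene]-2-(methoxymethyl)pyrrolidin-1-amine | COC[C@@H]1CCCN1N=C1CC[C@H]1C/C=C(\C)CC/C=C(\C)CC/C=C(\C)CCC=C(C)C | intermediate
7 | hydrazone 6 with one methylsulfanyl group on the unsubstituted α-carbon (configuration at that carbon not defined) | COC[C@@H]1CCCN1N=C1C(SC)C[C@H]1C/C=C(\C)CC/C=C(\C)CC/C=C(\C)CCC=C(C)C | intermediate
8 | (2S)-N-[(4R)-2,2-bis(methylsulfanyl)-4-GG-cyclobutylidene]-2-(methoxymethyl)pyrrolidin-1-amine | COC[C@@H]1CCCN1N=C1C(SC)(SC)C[C@H]1C/C=C(\C)CC/C=C(\C)CC/C=C(\C)CCC=C(C)C | intermediate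
9 | (4R)-2,2-bis(methylsulfanyl)-4-GG-cyclobutan-1-one | O=C1C(SC)(SC)C[C@H]1C/C=C(\C)CC/C=C(\C)CC/C=C(\C)CCC=C(C)C | intermediate
10 | (1R,4R)-2,2-bis(methylsulfanyl)-4-GG-cyclobutan-1-ol (cis) | CSC1(SC)[C@H](O)[C@H](C/C=C(\C)CC/C=C(\C)CC/C=C(\C)CCC=C(C)C)C1 | intermediate
11 | {[(1R,4R)-2,2-bis(methylsulfanyl)-4-GG-cyclobutyl]oxymethoxy}tri(propan-2-yl)silane | CSC1(SC)[C@H](OCO[Si](C(C)C)(C(C)C)C(C)C)[C@H](C/C=C(\C)CC/C=C(\C)CC/C=C(\C)CCC=C(C)C)C1 | intermediate
12 | (2R,3R)-3-GG-2-{[tri(propan-2-yl)silyl]oxymethoxy}cyclobutan-1-one (cis) | O=C1[C@H](OCO[Si](C(C)C)(C(C)C)C(C)C)[C@H](C/C=C(\C)CC/C=C(\C)CC/C=C(\C)CCC=C(C)C)C1 | intermediate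
13 | 4-(trimethylsilyl)but-3-yn-1-ol | C[Si](C)(C)C#CCCO | starting material
14 | 4-(trimethylsilyl)but-3-ynoic acid | C[Si](C)(C)C#CCC(=O)O | intermediate
15 | methyl 4-(trimethylsilyl)but-3-ynoate | COC(=O)CC#C[Si](C)(C)C | intermediate
16 | methyl 2-[(3R,4R)-6-oxo-4-GG-3-{[tri(propan-2-yl)silyl]oxymethoxy}-2-(trimethylsilyl)cyclohex-1-en-1-yl]acetate | COC(=O)CC1=C([Si](C)(C)C)[C@H](OCO[Si](C(C)C)(C(C)C)C(C)C)[C@H](C/C=C(\C)CC/C=C(\C)CC/C=C(\C)CCC=C(C)C)CC1=O | intermediate
17 | methyl 2-[(3R,4R)-3-hydroxy-6-oxo-4-GG-2-(trimethylsilyl)cyclohex-1-en-1-yl]acetate | COC(=O)CC1=C([Si](C)(C)C)[C@H](O)[C@H](C/C=C(\C)CC/C=C(\C)CC/C=C(\C)CCC=C(C)C)CC1=O | intermediate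
18 | methyl 2-[(3R,4R)-3-hydroxy-6-oxo-4-GG-cyclohex-1-en-1-yl]acetate | COC(=O)CC1=C[C@H](O)[C@H](C/C=C(\C)CC/C=C(\C)CC/C=C(\C)CCC=C(C)C)CC1=O | target

**Step count and risks**

Total steps: 12. Longest linear sequence: 9 steps (steps 2–8, 11 and 12 from cyclobutanone; equally steps 1, 3–8, 11 and 12 from geranylgeraniol).

Steps most likely to fail:

1. Step 11 (the step proposed as a new method). What may go wrong: insertion into the unsubstituted ring bond instead of the oxygenated one, β-hydride loss from the alkylnickel, or isomerisation and oligomerisation of the alkyne. The fallback uses known reactions only and builds the enone on a preformed six-membered ring; it sets out from 2 and comes back at 18.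
   - Commercial 1,4-dioxaspiro[4.5]decan-8-one is condensed with 4 to the SAMP hydrazone F1.
   - F1 is alkylated (LiN(i-Pr)2; 2) to the alkylated hydrazone F2, which is hydrolysed with oxalic acid to the ketal ketone F3.
   - Kinetic enolisation on the methylene side (LiN(i-Pr)2, −78 °C) and one-pot dehydrogenation with N-tert-butylbenzenesulfinimidoyl chloride give the ketal enone F4.
   - LiBH(s-Bu)3 reduces the carbonyl from the face opposite the chain to the cis allylic alcohol F5; conjugate reduction is blocked because the β-carbon adjoins the ketal carbon.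
   - Aqueous acid unmasks the cis hydroxy enone F6, and I2/pyridine gives the α-iodo enone F7.
   - Negishi-type coupling of F7 with the Reformatsky reagent F8 (from methyl bromoacetate and zinc; Pd(PPh3)4, THF) gives 18.

2. Step 12. What may go wrong: exposure of the γ-hydroxy enone to basic fluoride leads to dehydration towards the arene or migration of the double bond, or the cleavage stalls at the hemiacetal or the C-silyl stage. The fallback separates O-deprotection from C-desilylation by using an oxidatively removable ether; it sets out from 10 and comes back at 18.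
   - 10 is converted (NaH, 4-methoxybenzyl chloride, Bu4NI) into the 4-methoxybenzyl ether F9.
   - F9 is hydrolysed as in step 8 to the cyclobutanone F10, which is ring-expanded with 15 as in step 11 to the silyl enone F11.
   - DDQ in buffered CH2Cl2–water removes the benzyl ether under neutral conditions and gives 17, now isolated.
   - One equivalent of acetic-acid-buffered Bu4NF at 0 °C desilylates 17 to 18.

3. Step 4. What may go wrong: proton transfer between the azaenolate and the monosulfenylated product gives mixtures, or the azaenolate equilibrates towards the substituted α-carbon and configuration is lost. The fallback installs the masked ketone before the stereocentre; it sets out from 3 and comes back at 8.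
   - 3 is converted with pyrrolidine into the enamine F12.
   - F12 is bis-sulfenylated with MeSSO2Me and Et3N and hydrolysed to 2,2-bis(methylsulfanyl)cyclobutanone F13.
   - F13 is condensed with 4 to the hydrazone F14, whose only α-methylene is deprotonated (LiN(i-Pr)2) and alkylated with 2 to give 8.

**Further compounds**

F1 | step 11 | (S)-N-(1,4-dioxaspiro[4.5]decan-8-ylidene)-2-(methoxymethyl)pyrrolidin-1-amine | COC[C@@H]1CCCN1N=C1CCC2(CC1)OCCO2
F2 | step 11 | SAMP hydrazone of (7R)-7-GG-1,4-dioxaspiro[4.5]decan-8-one | COC[C@@H]1CCCN1N=C1CCC2(OCCO2)C[C@H]1C/C=C(\C)CC/C=C(\C)CC/C=C(\C)CCC=C(C)C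
F3 | step 11 | (7R)-7-GG-1,4-dioxaspiro[4.5]decan-8-one | O=C1CCC2(OCCO2)C[C@H]1C/C=C(\C)CC/C=C(\C)CC/C=C(\C)CCC=C(C)C
F4 | step 11 | F3 with a C9=C10 double bond (ketal enone, GG on the sp3 α-carbon of the ketone) | O=C1C=CC2(OCCO2)C[C@H]1C/C=C(\C)CC/C=C(\C)CC/C=C(\C)CCC=C(C)C
F5 | step 11 | cis allylic alcohol from F4 (OH and GG cis, ketal retained) | C1=C[C@H](O)[C@H](C/C=C(\C)CC/C=C(\C)CC/C=C(\C)CCC=C(C)C)CC12OCCO2
F6 | step 11 | (4R,5R)-4-hydroxy-5-GG-cyclohex-2-en-1-one | O=C1C=C[C@H](O)[C@H](C/C=C(\C)CC/C=C(\C)CC/C=C(\C)CCC=C(C)C)C1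
F7 | step 11 | (4R,5R)-4-hydroxy-2-iodo-5-GG-cyclohex-2-en-1-one | O=C1C(I)=C[C@H](O)[C@H](C/C=C(\C)CC/C=C(\C)CC/C=C(\C)CCC=C(C)C)C1
F8 | step 11 | bromo(2-methoxy-2-oxoethyl)zinc | COC(=O)C[Zn]Br
F9 | step 12 | 4-methoxybenzyl ether of 10 | CSC1(SC)[C@H](OCc2ccc(OC)cc2)[C@H](C/C=C(\C)CC/C=C(\C)CC/C=C(\C)CCC=C(C)C)C1
F10 | step 12 | (2R,3R)-3-GG-2-[(4-methoxybenzyl)oxy]cyclobutan-1-one | O=C1[C@H](OCc2ccc(OC)cc2)[C@H](C/C=C(\C)CC/C=C(\C)CC/C=C(\C)CCC=C(C)C)C1
F11 | step 12 | methyl 2-[(3R,4R)-3-[(4-methoxybenzyl)oxy]-6-oxo-4-GG-2-(trimethylsilyl)cyclohex-1-en-1-yl]acetate | COC(=O)CC1=C([Si](C)(C)C)[C@H](OCc2ccc(OC)cc2)[C@H](C/C=C(\C)CC/C=C(\C)CC/C=C(\C)CCC=C(C)C)CC1=O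
F12 | step 4 | 1-(cyclobut-1-en-1-yl)pyrrolidine | C1CCN(C1)C1=CCC1
F13 | step 4 | 2,2-bis(methylsulfanyl)cyclobutan-1-one | O=C1CCC1(SC)SC
F14 | step 4 | (S)-N-[2,2-bis(methylsulfanyl)cyclobutylidene]-2-(methoxymethyl)pyrrolidin-1-amine | COC[C@@H]1CCCN1N=C1CCC1(SC)SC
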